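Numbering: five-membered ring C1(Me)–C2–C3–C4–C5, seven-membered ring C1–C5–C6–C7=C8(Me)–C9(=O)–C10. Everything rests on cutting C5–C6 and C1–C10: the segment C6(OH)–C7=C8(Me)–C9(=O)–C10 is read as an 8-oxabicyclo[3.2.1]oct-3-en-2-one whose oxygen bridge, from C6 to C10, has been opened reductively at C10. One (5+2) cycloaddition of 4-methyl-3-oxidopyrylium across the C1=C5 double bond of 3-methylcyclopent-2-enone forms both bonds, the seven-membered carbocycle, quaternary C1 and the C6 oxygen. Its precursor is the Achmatowicz-derived 6-acetoxy-4-methyl-2H-pyran-3(6H)-one; bridge opening, inversion at C5, isopropyl addition with aroylation at C4 and desilylation finish the route.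

Key step: step 3

Remark: β means the face of the C1 methyl group and α the opposite face; (3-methylfuran-2-yl)methanol is taken as a catalogue compound.

Step 1
Reactants: 1 (3-methylfuran-2-yl)methanol
Product: 2 6-hydroxy-4-methyl-2H-pyran-3(6H)-one (racemic hemiacetal)
Conditions: mCPBA, CH2Cl2, 0 °C
Reagents that add atoms: mCPBA (3-chloroperoxybenzoic acid), OOC(=O)c1cccc(Cl)c1
Why: Achmatowicz rearrangement, in which oxidation of the furan, opening to the cis-enedione and hemiacetal closure by the primary alcohol give the pyranone with the methyl group α to the ketone; the hemiacetal centre is racemic and is destroyed in step 3.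

Step 2
Reactants: 2 6-hydroxy-4-methyl-2H-pyran-3(6H)-one
Product: 3 6-acetoxy-4-methyl-2H-pyran-3(6H)-one (racemic)
Conditions: Ac2O, pyridine, DMAP (cat.), CH2Cl2, 0 °C
Reagents that add atoms: acetic anhydride, CC(=O)OC(C)=O
Why: DMAP-catalysed O-acetylation of the hemiacetal hydroxyl, run cold so that the acetate does not ionise prematurely; no stereocentre of consequence is formed.

Step 3
Reactants: 3 6-acetoxy-4-methyl-2H-pyran-3(6H)-one; 4 3-methylcyclopent-2-en-1-one
Product: 6 racemic exo cycloadduct rel-(3aR,4S,8S,8aS)-6,8a-dimethyl-1,2,3a,4,8,8a-hexahydro-4,8-epoxyazulene-3,7-dione, via 4-methyl-3-oxidopyrylium ylide 5 (not isolated)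
Conditions: 4 (10 equiv), i-Pr2NEt, MeCN, 60 °C, slow addition of 3
Reagents that add atoms: none
Why: The amine removes the C2–H of 3 and acetate leaves, giving the planar 4-methyl-3-oxidopyrylium 5, a five-atom 4π dipole that adds suprafacially across the C1=C5 bond of 4 in a thermally allowed (5+2) cycloaddition; the closest known reaction is the base-mediated oxidopyrylium–alkene cycloaddition with acrylates, vinyl ketones and cyclic enones, applied here to a β-methyl enone. The seven-membered carbocycle closes by intermolecular cycloaddition, both ring bonds (C5–C6 and C1–C10) forming in the one step, and the same two bonds complete the oxygen-bridged five-membered ring C1–C5–C6–O–C10. C1 and C5 come out cis because the alkene is held in the five-membered ring, C6 and C10 are cis through the bridge, and the exo approach (cyclopentanone on the side of the bridge oxygen, C1–Me and C5–H under the enone bridge) relates the two pairs; no absolute control is exerted and the racemate is resolved in step 4. The step needs the regiochemistry in which the ylide terminus next to the oxide (future C10) bonds to the enone β-carbon C1 and the acetal-derived terminus (future C6) to the α-carbon C5, the normal polarity match between the nucleophilic oxide-flanked carbon and the Michael acceptor, and it needs exo selectivity, which should be favoured because the endo mode forces the C2–C3 methylenes and the C4 carbonyl against the oxido-enone face. Ylide dimerisation is held back by slow addition of 3 into a large excess of the cheap, recoverable enone, and the diastereomers are separable should some endo adduct form.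

Step 4
Reactants: 6 racemic exo cycloadduct
Product: 7 (3aR,4S,8S,8aS)-6,8a-dimethyl-1,2,3a,4,8,8a-hexahydro-4,8-epoxyazulene-3,7-dione (single enantiomer; C1–Me β, C5–H β, bridge oxygen α on C6 and C10)
Conditions: preparative SFC on amylose tris(3,5-dimethylphenylcarbamate), CO2/MeOH
Reagents that add atoms: none
Why: Chromatographic resolution of enantiomers on a polysaccharide chiral stationary phase, for which the rigid enone chromophore is well suited; no stereocentre is formed and the absolute configuration of the enantiomer carried on is to be confirmed crystallographically.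

Step 5
Reactants: 7 (3aR,4S,8S,8aS) cycloadduct
Product: 8 (3aR,4S,8aR)-4-hydroxy-6,8a-dimethyl-1,2,3a,4,8,8a-hexahydroazulene-3,7-dione (cis-fused; C5–H β, C6–OH α)
Conditions: SmI2, THF/MeOH, −78 °C
Reagents that add atoms: none
Why: Samarium diiodide reduction of an α-alkoxy ketone, in which the C9 ketyl expels the C10–O bond, a second electron gives the samarium enolate and MeOH protonates it at C10 back to the conjugated enone; the C6–O bond is untouched so C6 keeps its configuration, C10 ceases to be stereogenic and the unactivated C4 ketone is not reduced at −78 °C.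

Step 6
Reactants: 8 (3aR,4S,8aR) hydroxy dione
Product: 9 (3aR,4S,8aR)-4-[(tert-butyldimethylsilyl)oxy]-6,8a-dimethyl-1,2,3a,4,8,8a-hexahydroazulene-3,7-dione (cis-fused)
Conditions: TBSOTf, 2,6-lutidine, CH2Cl2, −78 °C
Reagents that add atoms: tert-butyldimethylsilyl trifluoromethanesulfonate, CC(C)(C)[Si](C)(C)OS(=O)(=O)C(F)(F)F
Why: Silylation of the secondary allylic alcohol, which at −78 °C with a hindered pyridine base outruns silyl enol ether formation at either ketone; it removes the free β-hydroxy ketone (retro-aldol, chelation) before base treatment and no stereocentre changes.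

Step 7
Reactants: 9 cis-fused silyl ether
Product: 10 (3aS,4S,8aR)-4-[(tert-butyldimethylsilyl)oxy]-6,8a-dimethyl-1,2,3a,4,8,8a-hexahydroazulene-3,7-dione (trans-fused; C5–H α)
Conditions: DBU (cat.), toluene, 23 °C; recovered 9 recycled
Reagents that add atoms: none
Why: Base-mediated α-epimerisation through the C4 enolate equilibrates C5 under thermodynamic control; the trans-fused ketone (C1–Me and C5–H anti, the C6 silyloxy group no longer under the cyclopentanone on the concave face) is separated by chromatography and recovered 9 is re-equilibrated, so the step delivers 10 even if it is not the major isomer at equilibrium.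

Step 8
Reactants: 11 4-hydroxybenzoic acid
Product: 12 tert-butyldimethylsilyl 4-[(tert-butyldimethylsilyl)oxy]benzoate
Conditions: TBSCl, imidazole, DMF, 23 °C
Reagents that add atoms: tert-butyldimethylsilyl chloride, CC(C)(C)[Si](C)(C)Cl
Why: Imidazole-promoted silylation of both the phenol and the carboxylic acid; no stereochemistry is involved.

Step 9
Reactants: 12 bis-silylated 4-hydroxybenzoic acid
Product: 13 4-[(tert-butyldimethylsilyl)oxy]benzoyl chloride
Conditions: (COCl)2, DMF (cat.), CH2Cl2, 0 to 23 °C
Reagents that add atoms: oxalyl chloride, O=C(Cl)C(Cl)=O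
Why: Silyl esters are converted directly into acyl chlorides by the chloroiminium reagent from oxalyl chloride and DMF under neutral conditions, which leaves the aryl silyl ether intact.

Step 10
Reactants: 10 trans-fused silyl ether dione; 13 4-[(tert-butyldimethylsilyl)oxy]benzoyl chloride
Product: 15 (3R,3aS,4S,8aR)-4-[(tert-butyldimethylsilyl)oxy]-6,8a-dimethyl-7-oxo-3-(propan-2-yl)-1,2,3,3a,4,7,8,8a-octahydroazulen-3-yl 4-[(tert-butyldimethylsilyl)oxy]benzoate, via chloromagnesium C4-alkoxide 14 (not isolated)
Conditions: i-PrMgCl, LaCl3·2LiCl, THF, −78 °C; then 13, DMAP, −78 to 23 °C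
Reagents that add atoms: isopropylmagnesium chloride, CC(C)[Mg]Cl
Why: Lanthanum-promoted Grignard 1,2-addition followed by O-acylation of the alkoxide in the same flask; the weakly basic reagent should add to the saturated C4 ketone faster than to the cross-conjugated, α-methylated C9 enone and without enolising C5, it attacks the α face of C4 (next to the small C5–H, anti to the C5–C6 bond) so that the new C4 oxygen is β, and the hindered alkoxide 14 is trapped by the acylpyridinium formed from 13 and DMAP.

Step 11
Reactants: 15 bis-silyl protected ester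
Product: 16 (3R,3aS,4S,8aR)-4-hydroxy-6,8a-dimethyl-7-oxo-3-(propan-2-yl)-1,2,3,3a,4,7,8,8a-octahydroazulen-3-yl 4-hydroxybenzoate (target; route numbering 1R,4R,5S,6S)
Conditions: HF·pyridine, pyridine, THF, 0 to 23 °C
Reagents that add atoms: none
Why: Fluoride-driven cleavage of the aryl and the secondary alkyl silyl ether under buffered, non-basic conditions, so that no C6 alkoxide is formed that could take over the aroyl group from the tertiary C4 ester; no stereocentre is touched.

Compound list
1 | (3-methylfuran-2-yl)methanol | Cc1ccoc1CO | starting material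
2 | 6-hydroxy-4-methyl-2H-pyran-3(6H)-one, racemic | CC1=CC(O)OCC1=O | intermediate
3 | 6-acetoxy-4-methyl-2H-pyran-3(6H)-one, racemic | CC(=O)OC1C=C(C)C(=O)CO1 | intermediate
4 | 3-methylcyclopent-2-en-1-one | CC1=CC(=O)CC1 | starting material
5 | 4-methyl-3-oxidopyrylium ylide (not isolated) | Cc1cc[o+]cc1[O-] | intermediate
6 | racemic exo cycloadduct, rel-(3aR,4S,8S,8aS)-6,8a-dimethyl-1,2,3a,4,8,8a-hexahydro-4,8-epoxyazulene-3,7-dione (both enantiomers written) | CC1=C[C@@H]2O[C@H](C1=O)[C@@]3(C)CCC(=O)[C@@H]23.CC1=C[C@H]2O[C@@H](C1=O)[C@]3(C)CCC(=O)[C@H]23 | intermediate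
7 | (3aR,4S,8S,8aS)-6,8a-dimethyl-1,2,3a,4,8,8a-hexahydro-4,8-epoxyazulene-3,7-dione | CC1=C[C@@H]2O[C@H](C1=O)[C@@]3(C)CCC(=O)[C@@H]23 | intermediate
8 | (3aR,4S,8aR)-4-hydroxy-6,8a-dimethyl-1,2,3a,4,8,8a-hexahydroazulene-3,7-dione, cis-fused | CC1=C[C@H](O)[C@H]2[C@](C)(CCC2=O)CC1=O | intermediate
9 | (3aR,4S,8aR)-4-[(tert-butyldimethylsilyl)oxy]-6,8a-dimethyl-1,2,3a,4,8,8a-hexahydroazulene-3,7-dione, cis-fused | CC1=C[C@H](O[Si](C)(C)C(C)(C)C)[C@H]2[C@](C)(CCC2=O)CC1=O | intermediate
10 | (3aS,4S,8aR)-4-[(tert-butyldimethylsilyl)oxy]-6,8a-dimethyl-1,2,3a,4,8,8a-hexahydroazulene-3,7-dione, trans-fused | CC1=C[C@H](O[Si](C)(C)C(C)(C)C)[C@@H]2[C@](C)(CCC2=O)CC1=O | intermediate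
11 | 4-hydroxybenzoic acid | OC(=O)c1ccc(O)cc1 | starting material
12 | tert-butyldimethylsilyl 4-[(tert-butyldimethylsilyl)oxy]benzoate | CC(C)(C)[Si](C)(C)OC(=O)c1ccc(O[Si](C)(C)C(C)(C)C)cc1 | intermediate
13 | 4-[(tert-butyldimethylsilyl)oxy]benzoyl chloride | CC(C)(C)[Si](C)(C)Oc1ccc(cc1)C(Cl)=O | intermediate
14 | chloromagnesium C4-alkoxide of the isopropyl adduct of 10 (not isolated) | CC1=C[C@H](O[Si](C)(C)C(C)(C)C)[C@@H]2[C@](C)(CC[C@@]2(O[Mg]Cl)C(C)C)CC1=O | intermediate
15 | (3R,3aS,4S,8aR)-4-[(tert-butyldimethylsilyl)oxy]-6,8a-dimethyl-7-oxo-3-(propan-2-yl)-1,2,3,3a,4,7,8,8a-octahydroazulen-3-yl 4-[(tert-butyldimethylsilyl)oxy]benzoate | CC1=C[C@H](O[Si](C)(C)C(C)(C)C)[C@@H]2[C@](C)(CC[C@@]2(OC(=O)c2ccc(O[Si](C)(C)C(C)(C)C)cc2)C(C)C)CC1=O | intermediate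
16 | (3R,3aS,4S,8aR)-4-hydroxy-6,8a-dimethyl-7-oxo-3-(propan-2-yl)-1,2,3,3a,4,7,8,8a-octahydroazulen-3-yl 4-hydroxybenzoate | CC1=C[C@H](O)[C@@H]2[C@](C)(CC[C@@]2(OC(=O)c2ccc(O)cc2)C(C)C)CC1=O | target

Total step count: 11. Longest linear sequence: 9 steps (steps 1–7, 10, 11); steps 8 and 9 form a two-step side branch.

Steps most likely to fail

1. Step 3. The ylide may dimerise faster than it adds to the hindered, weakly electrophilic β,β-disubstituted enone, and discrimination between exo and endo approach may be low. The fallback sets out from 3 and comes back to the route at 8. The enone is replaced by the commercial 2-bromo-3-methylcyclopent-2-en-1-one F1, whose halogen lowers the LUMO of the 2π partner. The same amine-mediated (5+2) cycloaddition should give the racemic C5-bromo exo cycloadduct F2, and resolution on the same chiral phase the enantiomer F3. Excess SmI2 (THF/MeOH, −78 °C) would then remove the bromine and open the bridge in one operation; protonation of the C4 enolate on its open β face returns the cis-fused hydroxy dione 8.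

2. Step 7. The equilibrium may lie on the side of the cis-fused ketone, and long exposure to base may start β-elimination of the C6 silyloxy group. The fallback sets out from 9 and comes back at 10, replacing thermodynamic control by reagent-controlled kinetic protonation. Equilibrating silylation (TMSOTf, Et3N, CH2Cl2, 23 °C) would give the bis(trimethylsilyl) enol ether F4 (C4=C5 enol ether and C9=C10 dienol ether). F4 would be protonated at −78 °C with a chiral Lewis acid-assisted Brønsted acid (SnCl4·BINOL, the BINOL enantiomer chosen to deliver the proton to the α face of C5). The C9 dienol ether is protonated at C10 back to the enone in the same operation.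

3. Step 10. The hindered tertiary alkoxide may resist acylation in the pot, and part of the reagent may attack the C9 enone or act as a hydride donor at C4. The fallback sets out from 10 and comes back at 15, separating C–C bond formation from ester formation. The addition is run alone (i-PrMgCl, LaCl3·2LiCl, THF, −78 °C, NH4Cl work-up) and the tertiary alcohol F5 is isolated and purified. F5 is then acylated as its potassium alkoxide (KHMDS, THF, −78 °C, then 13).

Further compounds
F1 | step 3 | 2-bromo-3-methylcyclopent-2-en-1-one | CC1=C(Br)C(=O)CC1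
F2 | step 3 | racemic C5-bromo exo cycloadduct (3a-bromo-6,8a-dimethyl-1,2,3a,4,8,8a-hexahydro-4,8-epoxyazulene-3,7-dione, both enantiomers written) | CC1=C[C@@H]2O[C@H](C1=O)[C@@]3(C)CCC(=O)[C@@]23Br.CC1=C[C@H]2O[C@@H](C1=O)[C@]3(C)CCC(=O)[C@]23Br
F3 | step 3 | C5-bromo exo cycloadduct, single enantiomer with bromine β on C5 and the bridge oxygen α | CC1=C[C@@H]2O[C@H](C1=O)[C@@]3(C)CCC(=O)[C@@]23Br
F4 | step 7 | bis(trimethylsilyl) enol ether of 9 (C4=C5 and C9=C10 silyl enol ethers, C6 silyl ether kept) | CC1=C[C@H](O[Si](C)(C)C(C)(C)C)C2=C(O[Si](C)(C)C)CC[C@]2(C)C=C1O[Si](C)(C)C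
F5 | step 10 | tertiary alcohol, (3R,3aS,4S,8aR)-4-[(tert-butyldimethylsilyl)oxy]-3-hydroxy-6,8a-dimethyl-3-(propan-2-yl)-octahydroazulen-7-one | CC1=C[C@H](O[Si](C)(C)C(C)(C)C)[C@@H]2[C@](C)(CC[C@@]2(O)C(C)C)CC1=O
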